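Summer nearly is the flask: the charges match except for the added ligand.

| setting | midnight | noon | summer | flask |
|---|---|---|---|---|
| left-handed substrate | 28 mM | 44 mM | 20 mM | 20 mM |
| right-handed substrate | 28 mM | 44 mM | 20 mM | 20 mM |
| coupling partner | 44 mM | 44 mM | 44 mM | 44.0 mM |
| racemization catalyst | 44 µM | 44 µM | 44 µM | 44 µM |
| precatalyst | 60 µM | 60 µM | 60 µM | 60 µM |
| added ligand | 35 µM | 35 µM | 70 µM | 35 µM |
| remark | run made earlier | run made earlier | run made earlier |  |
| time |  |  |  | 10 d |

- midnight (time / d: left-handed product / %, right-handed product / %): 0.833: 0, 0; 2.50: 7, 0; 4.00: 13, 2; 6.00: 21, 4; 10.0: 34, 6; 12.0: 35, 8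
- noon (time / d: left-handed product / %, right-handed product / %): 1.04: 2, 0; 1.67: 5, 0; 2.50: 7, 2; 4.00: 11, 2; 8.00: 24, 3; 12.0: 27, 6
- summer (time / d: left-handed product / %, right-handed product / %): 2.50: 8, 1; 5.00: 15, 4; 8.00: 28, 5; 10.0: 32, 7; 12.0: 36, 7

(each reading ± 1.5 percentage points)

- free catalyst is single-handed; left-handed substrate and right-handed substrate are mirror images of each other, charged as a racemate, each of them at the stated concentration
- an excess is the difference of the two amounts in percent of their sum
- an excess is below zero if the other one leads

- left-handed product and right-handed product together, in percent of the left-handed substrate and right-handed substrate charged together, at 10 d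
- excess of left-handed product over right-handed product in the product at 10 d
- whether the exchange between left-handed substrate and right-handed substrate keeps pace with the reaction: how far the product's excess at 10 d gets from its value without exchange to its value with instant exchange (above 80% keeps pace, below 20% hardly takes part, else lags behind)

At 10.0 d, summer's two products together read 39.0%. Midnight, with more substrate and less ligand, reads 40.0% at 10.0 d, about the same percentage consumed as summer. That points to one number, the depth N: the natural logarithm of substrate charged over substrate left, scaled from summer by time, partner charge and precatalyst charge. For the flask, N = 0.494. It counts how many times the substrate has fallen by a factor e, so y reads 39.0%.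

Is one number enough? At 12.0 d, N predicts 44.7%. Midnight reads 43.0%, but noon reads 33.0%, and in noon the partner is the limiting reagent. The flask's partner charge covers its substrate charge, as summer's does, so N is kept for y. N is blind to handedness, however. At 10.0 d, the excess reads 70.0% in midnight and 64.1% in summer. The flask has midnight's ligand and summer's substrate, so this reckoning puts eP between the two readings and leaves the pace open.

The forecast gives y 39%, eP 67% and exchange that lags behind, reasoning that “The flask should therefore resemble summer and midnight”.

The flask gives y 39.0% and eP 69.4%; exchange lags behind, getting 46% of the way.

    coupling partner + free catalyst + left-handed substrate → free catalyst + left-handed product (k = 15200 L² mol⁻² h⁻¹)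
    coupling partner + free catalyst + right-handed substrate → free catalyst + right-handed product (k = 2220 L² mol⁻² h⁻¹)
    precatalyst → free catalyst (k = 0.00714 h⁻¹)
    racemization catalyst + added ligand ⇌ idle complex, settled at all times (K = 1.00 × 10⁶ L mol⁻¹)
    left-handed substrate + racemization catalyst ⇌ right-handed substrate + racemization catalyst, rate k5*[racemization catalyst]*[left-handed substrate] forward; the back reaction follows from the equilibrium constant (k = 395 L mol⁻¹ h⁻¹)
    2 free catalyst ⇌ resting dimer, settled at all times (K = 1.98 × 10⁵ L mol⁻¹)

The substrates left in the flask give a depth of 0.494, against N = 0.494. The neighbour flask charged with 0.024 mM of precatalyst scales to a depth of 0.198, smaller than N, which reads 18.0%. Yet that neighbour gives 27.6%, more than that reckoning. In that neighbour, free catalyst stands at 24.6% and resting dimer at 57.4% of the catalyst charged, against 16.6% and 65.4% in the flask.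

The runs are calculated for an exercise; the scatter is artificial.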